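The making of target is slow, so the question is how much of it survives substrate when the same amounts are charged in four ways.

    substrate + target → side product (k1 = 88 /M/s)
    substrate + reagent → target, rate k2*[substrate]^0.5*[reagent]^0.5 (k2 = 0.0063 /s)
    reagent + target ⇌ idle adduct, settled at all times (K3 = 350 /M)

| setting | alpha | zeta | delta | epsilon |
|---|---|---|---|---|
| substrate | 0.0020 M (fed, over 30.0 s) | 0.0020 M | 0.0020 M | 0.0020 M |
| reagent | 2.20 mM | 2.20 mM | 2.20 mM (fed, over 30.0 s) | 2.20 mM |
| time | 30 s |  | 30 s | 30 s |
| remark | a stirred flask in which substrate is dosed at a steady rate over 30.0 s without added volume, worked up at 30 s | a single well-mixed tank run continuously and read at steady state, 30 s in it on average | all but reagent at the start; reagent goes in evenly over 30.0 s, the run ends at 30 s | a closed flask charged with all of it at once and left for 30 s |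

- percent here means substrate units held: one side product counts as two
- what is said of target includes idle adduct
- the stated concentrations are those of everything mixed, before any reaction; amounts are the same in each set-up
- the feed brings no volume worth counting
- run time (alpha): 30 s

1. the set-up with the highest share of target in all that became target or side product, at the outlet or at the end ("none" if the first two lie within 2 percentage points) (alpha / zeta / delta / epsilon / none)
2. share of target in all that became target or side product, at the outlet or at the end, alpha
3. share of target in all that became target or side product, at the outlet or at the end, zeta
4. share of target in all that became target or side product, at the outlet or at the end, delta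
5. share of target in all that became target or side product, at the outlet or at the end, epsilon

Divide the rate of target's loss by the rate of its making, and time drops out. The ratio is free target times the square root of substrate over reagent, divided by the balance level, the constant of making over the constant of loss, 0.0716 mM. When that ratio reaches one, target stops rising: this is the usual quasi-steady state. Idle adduct multiplies the free amount by one plus 0.770, so at whole charges target stands near 0.133 mM.

Making runs at 0.0132 mM/s with undiminished charges, which gives 0.396 mM in epsilon. Dosing either partner evenly cuts this to 0.264 mM. Each side product consumed one target and counts double, so the share is target held over twice the amount made minus target held. That gives 20.1% for epsilon and 33.6% for alpha.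

At whole charges this reckoning ties delta with alpha, and that is the weak link, since target trails its balance by 10.1 s, less than the run. Delta's balance is therefore the one for the reagent dosed one lag earlier, 1.46 mM. This gives 0.0926 mM and a share of 21.2%. This reckoning commits to alpha and leaves the tank open.

The forecast also names alpha, with 33.5%, 17.5% for zeta, 23.7% for delta, which is above this reckoning, and 21% for epsilon: “excess reagent sequesters it”, it says of target in alpha.

The simulation gives alpha with 33.3%, then zeta 17.5%, delta 23.9% and epsilon 21.0%. The forecast would fail on a late reading: at 300 s, target is 11.9% in alpha, 11.9% in delta and 11.9% in epsilon. From alpha's substrate and reagent at 30.0 s, the balance level gives target 6.45% of the substrate charged, and the flask holds 5.97%.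

Read at 2.0 min, alpha's remaining substrate and reagent give a balance of 9.53%, and so a share of 11.7% of the substrate lost. The computed flask holds 8.06%, a share of 9.87%.

Its constants were chosen freely; the run is a simulation.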